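The alder run looks nearly like teal: same reagent, same free catalyst, a little more substrate. Blue is a different recipe, so I want one measure for both.

| flask | substrate | reagent | free catalyst | remark | time |
|---|---|---|---|---|---|
| larch | 0.050 M (fed, over 50 min) | 0.0525 M | 1.8 mM | run made earlier |  |
| oak | 0.050 M (fed, over 50 min) | 0.0525 M | 4.7 mM | run made earlier |  |
| alder | 0.058 M (fed, over 50 min) | 0.0525 M | 1.4 mM | run made earlier |  |
| teal | 0.050 M (fed, over 50 min) | 0.0525 M | 1.4 mM |  | 8.0 h |
| blue | 0.10 M | 0.0525 M | 3.0 mM | everything together at the start | 8.0 h |

| run | time / h | product / % |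
|---|---|---|
| larch | 0.417 | 1.0 |
| larch | 0.667 | 1.0 |
| larch | 1.00 | 3.4 |
| larch | 1.50 | 8.2 |
| larch | 2.50 | 12.6 |
| larch | 4.00 | 19.1 |
| larch | 6.00 | 31.2 |
| oak | 0.333 | 0 |
| oak | 0.833 | 7.4 |
| oak | 1.50 | 19.7 |
| oak | 2.50 | 29.9 |
| oak | 3.00 | 37.3 |
| oak | 4.00 | 45.0 |
| oak | 6.00 | 58.9 |
| alder | 0.500 | 1.0 |
| alder | 1.33 | 5.2 |
| alder | 2.50 | 9.1 |
| alder | 4.00 | 14.6 |
| alder | 6.00 | 21.5 |

(standard deviation of a reading: 1 percentage point)

- reactions considered so far: reagent + free catalyst -> catalyst intermediate A; substrate + catalyst intermediate A <-> catalyst intermediate B; catalyst intermediate A -> spent catalyst; catalyst intermediate B -> free catalyst + product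
- percentages count the whole charge, also what has not yet gone in

- which of the two ends with the higher amount of product, in percent of the substrate charged ("neither" if they lie within 2 percentage points) (teal / blue / neither)
- product at the end, in percent of the substrate charged, teal
- product at the end, in percent of the substrate charged, blue

First, the end state. The listed reactions spend one reagent per product, and blue holds less reagent than substrate, so in blue the reagent is the limiting reagent, with a ceiling of 52.5% of the substrate charged. Then, the speed.

I count the turnover rate (turnover frequency), the product made per catalyst charged per hour, averaged from the start to the last reading. Alder gives 1.48 h⁻¹ and larch gives 1.44 h⁻¹, and the two agree. Oak, with the most catalyst of the runs, reads lower, at 1.04 h⁻¹.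

Percent product is this rate times time times the loading, which is catalyst charged over substrate charged. Alder's loading is 2.41%, teal's is 2.80%, and blue's is 3.00%. With alder's rate, I reckon teal at 33.3% at 8.0 h and blue at 35.6%, which is below blue's ceiling. So I put blue ahead by 2.3 percentage points, narrowly past the margin. Oak is my warning, since blue has twice teal's catalyst on the same reagent.

The forecast differs from my reckoning. It gives teal 30% (27% to 33%), blue 29% (25% to 33%), and so neither, on the reading “with free catalyst resting and the first step limiting”.

The flask gives teal 28.7% and blue 36.0%, so blue ends higher, by 7.3 points.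

    reagent + free catalyst → catalyst intermediate A (k = 1.80 L mol⁻¹ min⁻¹)
    substrate + catalyst intermediate A ⇌ catalyst intermediate B (K = 688 L mol⁻¹, k = 1.92 L mol⁻¹ min⁻¹)
    catalyst intermediate A → spent catalyst (k = 0.00278 min⁻¹)
    catalyst intermediate B → free catalyst + product (k = 0.110 min⁻¹)

Over 8.0 h, blue's turnover rate is 1.50 h⁻¹ and teal's is 1.28 h⁻¹. At that time spent catalyst stands at 22.4% of the catalyst charged in blue and 39.8% in teal. The neighbouring flask is teal with 0.013 M of substrate, so its loading is 10.8%. Alder's rate would give it 128%, above the whole charge. The neighbouring flask gives 41.5%, a turnover rate of 0.482 h⁻¹, and its spent catalyst stands at 61.8% of the catalyst charged.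

The data were generated by integration with constants of no real substance; the scatter is artificial.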